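## Retrosynthetic overview

1. The target (a 2α,3α,7α,13,20-oxygenated labda-8(17),14-diene) is opened at the 7α-OH (allylic oxidation), the 2-O-angelate, the 20-O-acetate and C8=CH2 (Wittig), leading back to 8-ketone 27.
2. Key step: ring B of 27 is made by a one-carbon ring expansion of the trans-hydrindan-8-one 13 with the side-chain gem-dibromide 22. A β-oxido carbenoid 1,2-shift moves C10 from C8 to the new C9, which already carries C11–C16.
3. 13 comes from α-face dihydroxylation and acetonide protection of Δ2-hydrindenone 11; 11 from ring-closing metathesis of 10; 10 from an enantioselective conjugate reverse-prenylation/allylation of enone 4 (cyclopentenone + formaldehyde).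
4. 22 comes from (S)-2-methylglycidol and acetylide; C13 is taken from the chiral pool.
5. Ring order: cyclopentanone (bought) → ring A (metathesis) → ring B (ring expansion 5 → 6).

Assumption: positions are given in labdane numbering (C1–C20) throughout, and the enantiomer of the step 4 catalyst that gives the (S)-adduct is the one used.

## Route

Step 1
Reactants: 1 cyclopent-2-en-1-one; 2 formaldehyde
Product: 3 2-(hydroxymethyl)cyclopent-2-en-1-one
Conditions: 37% aq CH2O, imidazole (1 equiv), THF/H2O, 25 °C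
Reagents that add atoms: none
Why: Morita–Baylis–Hillman reaction: imidazole adds to the enone, the enolate captures formaldehyde (C20) and β-elimination returns the 2-substituted enone; no stereocentre is formed.

Step 2
Reactants: 3 2-(hydroxymethyl)cyclopent-2-en-1-one
Product: 4 2-{[(tert-butyldimethylsilyl)oxy]methyl}cyclopent-2-en-1-one
Conditions: tBuMe2SiCl, imidazole, CH2Cl2, 0 → 25 °C
Reagents that add atoms: tert-butyldimethylsilyl chloride, CC(C)(C)[Si](C)(C)Cl
Why: Standard imidazole-assisted silylation of the primary alcohol gives a bulky, weakly Lewis-basic ether that survives the Lewis acid, palladium, osmium, organolithium and ylide steps.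

Step 3
Reactants: 5 1-chloro-3-methylbut-2-ene (prenyl chloride)
Product: 7 trimethyl(3-methylbut-2-en-1-yl)silane, via prenylmagnesium chloride 6 (not isolated)
Conditions: Mg, THF, 0 °C; then Me3SiCl, 0 → 25 °C
Reagents that add atoms: chlorotrimethylsilane, C[Si](C)(C)Cl
Why: Grignard formation followed by silylation at the unhindered primary allyl terminus gives the γ,γ-dimethylallylsilane needed for a reverse-prenyl transfer.

Step 4
Reactants: 4 2-{[(tert-butyldimethylsilyl)oxy]methyl}cyclopent-2-en-1-one; 7 trimethyl(3-methylbut-2-en-1-yl)silane; 8 allyl methyl carbonate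
Product: 10 (2S,3S)-2-allyl-2-{[(tert-butyldimethylsilyl)oxy]methyl}-3-(2-methylbut-3-en-2-yl)cyclopentan-1-one, via silyl enol ether 9 (not isolated)
Conditions: IDPi acid [N,N′-bis(triflyl)imidodiphosphorimidate of 3,3′-bis(3,5-(CF3)2C6H3)-BINOL] (2 mol %, of the handedness that delivers (S)-9), toluene, −60 °C; evaporate; then Pd2(dba)3 (2.5 mol %), Ph2PCH2CH2PPh2 (6 mol %), Bu4N[Ph3SiF2] (35 mol %), THF, 25 °C
Reagents that add atoms: none
Why: Proposed new method: the confined silylium–IDPi ion pair (formed when the acid protodesilylates a trace of 7) O-silylates enone 4, and 7 attacks the β-carbon C5 through its γ-carbon (SE2′, so the quaternary C4 and its vinyl group arise directly) on the face left open by the chiral anion, which sets C5 (S); the β-silyl cation then passes Me3Si+ on, leaving the regiodefined enol ether 9. The closest known reactions are IDPi-catalysed Mukaiyama–Michael and Hosomi–Sakurai reactions and the achiral Tf2NH-catalysed conjugate Sakurai addition. The known fluoride-triggered Tsuji allylation of 9 then builds the quaternary C10, with allyl entering anti to the bulky C5 substituent (trans).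

Step 5
Reactants: 10 (2S,3S)-2-allyl-2-{[(tert-butyldimethylsilyl)oxy]methyl}-3-(2-methylbut-3-en-2-yl)cyclopentan-1-one
Product: 11 (3aS,7aS)-7a-{[(tert-butyldimethylsilyl)oxy]methyl}-4,4-dimethyl-2,3,3a,4,7,7a-hexahydro-1H-inden-1-one
Conditions: second-generation Hoveyda–Grubbs catalyst [RuCl2(H2IMes)(=CH-C6H4-2-OiPr)] (5 mol %), toluene, 80 °C
Reagents that add atoms: none
Why: Ring-closing metathesis of the allyl and neopentyl-type vinyl groups, helped by the gem-dimethyl group, closes ring A as the trans-fused Δ2-cyclohexene; both stereocentres are untouched.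

Step 6
Reactants: 11 (3aS,7aS)-7a-{[(tert-butyldimethylsilyl)oxy]methyl}-4,4-dimethyl-2,3,3a,4,7,7a-hexahydro-1H-inden-1-one
Product: 12 (3aS,5S,6R,7aS)-7a-{[(tert-butyldimethylsilyl)oxy]methyl}-5,6-dihydroxy-4,4-dimethyloctahydro-1H-inden-1-one
Conditions: OsO4 (2 mol %), N-methylmorpholine N-oxide, acetone/H2O, 25 °C
Reagents that add atoms: osmium tetroxide, O=[Os](=O)(=O)=O; N-methylmorpholine N-oxide, C[N+]1([O-])CCOCC1; water, O
Why: Upjohn syn-dihydroxylation: OsO4 adds to the Δ2 alkene from the α-face, away from the axial 4β-methyl and 10β-CH2OSi groups, giving the 2α,3α-diol.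

Step 7
Reactants: 12 (3aS,5S,6R,7aS)-7a-{[(tert-butyldimethylsilyl)oxy]methyl}-5,6-dihydroxy-4,4-dimethyloctahydro-1H-inden-1-one
Product: 13 5,6-O-isopropylidene acetal (acetonide) of 12
Conditions: Me2C(OMe)2, pyridinium p-toluenesulfonate (cat.), CH2Cl2, 25 °C
Reagents that add atoms: 2,2-dimethoxypropane, COC(C)(C)OC
Why: Acid-catalysed transketalisation of the cis-diol gives the five-membered acetonide, which masks both hydroxyls through the organolithium, ylide and fluoride steps.

Step 8
Reactants: 14 (S)-(2-methyloxiran-2-yl)methanol [(S)-2-methylglycidol]; 15 lithium acetylide–ethylenediamine complex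
Product: 16 (R)-2-methylpent-4-yne-1,2-diol
Conditions: 15 (2.5 equiv), DMSO, 25 °C; then H2O
Reagents that add atoms: none
Why: SN2 opening of the 2,2-disubstituted epoxide by acetylide at the unhindered CH2; the quaternary carbinol carbon (C13) is not touched, so its configuration comes unchanged from 14 (the descriptor changes only because the priorities change).

Step 9
Reactants: 16 (R)-2-methylpent-4-yne-1,2-diol
Product: 18 (R)-3-methylhex-1-en-5-yn-3-ol, via hydroxy aldehyde 17 (not isolated)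
Conditions: 2-iodoxybenzoic acid (IBX), EtOAc, 75 °C, filter; then Ph3PCH3Br, KOtBu, THF, 0 → 25 °C
Reagents that add atoms: methyltriphenylphosphonium bromide, C[P+](c1ccccc1)(c1ccccc1)c1ccccc1.[Br-]
Why: IBX oxidises only the primary alcohol without glycol cleavage, and the non-enolisable α-hydroxy aldehyde is methylenated at once by Wittig reaction to give the C14=C15 vinyl group; C13 is not involved.

Step 10
Reactants: 18 (R)-3-methylhex-1-en-5-yn-3-ol
Product: 19 (R)-tert-butyldimethyl[(3-methylhex-1-en-5-yn-3-yl)oxy]silane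
Conditions: tBuMe2SiOTf, 2,6-lutidine, CH2Cl2, 0 °C
Reagents that add atoms: tert-butyldimethylsilyl trifluoromethanesulfonate, CC(C)(C)[Si](C)(C)OS(=O)(=O)C(F)(F)F
Why: Silyl triflate/lutidine silylation of the hindered tertiary alcohol protects C13–OH so that it cannot trap the carbenoid later.

Step 11
Reactants: 19 (R)-tert-butyldimethyl[(3-methylhex-1-en-5-yn-3-yl)oxy]silane
Product: 21 (R)-4-[(tert-butyldimethylsilyl)oxy]-4-methylhex-5-enal, via alkenylborane 20 (not isolated)
Conditions: (c-C6H11)2BH, THF, 0 °C; then 30% H2O2, aq NaHCO3, 0 → 25 °C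
Reagents that add atoms: hydrogen peroxide, OO
Why: Hydroboration of the terminal alkyne with a bulky dialkylborane is anti-Markovnikov and faster than that of the neopentyl-type vinyl group; oxidation of the alkenylborane gives the aldehyde (C9).

Step 12
Reactants: 21 (R)-4-[(tert-butyldimethylsilyl)oxy]-4-methylhex-5-enal
Product: 22 (R)-tert-butyl[(6,6-dibromo-3-methylhex-1-en-3-yl)oxy]dimethylsilane
Conditions: (PhO)3P, Br2, Et3N, CH2Cl2, −78 → 0 °C
Reagents that add atoms: bromine, BrBr
Why: Deoxygenative gem-dibromination of the aldehyde by the bromophosphonium salt from triphenyl phosphite and bromine; no free bromine is present to attack the vinyl group.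

Step 13
Reactants: 22 (R)-tert-butyl[(6,6-dibromo-3-methylhex-1-en-3-yl)oxy]dimethylsilane; 13 5,6-O-isopropylidene acetal (acetonide) of 12
Product: 27 (13R)-13,20-bis(tert-butyldimethylsilyloxy)-2α,3α-isopropylidenedioxy-17-norlabd-14-en-8-one, via lithiated dibromide 23 (not isolated), via dibromo alkoxide 24 (not isolated), via oxido carbenoid 25 (not isolated), via lithium enolate 26 (not isolated)
Conditions: 22, LiN(iPr)2, THF, −100 °C; add 13; n-BuLi, −100 → 0 °C; aq NH4Cl; then K2CO3, MeOH, 25 °C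
Reagents that add atoms: none
Why: β-Oxido carbenoid ring enlargement (a semipinacol-type 1,2-shift): after Br/Li exchange the more substituted C10 migrates from C8 to the carbenoid carbon with loss of bromide, which inserts C9 between C8 and C10 and turns the cyclopentanone into ring B; C9 is then set by base equilibration to the equatorial side chain (9α-H).

Step 14
Reactants: 27 (13R)-13,20-bis(tert-butyldimethylsilyloxy)-2α,3α-isopropylidenedioxy-17-norlabd-14-en-8-one
Product: 28 (13R)-13,20-bis(tert-butyldimethylsilyloxy)-2α,3α-isopropylidenedioxylabda-8(17),14-diene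
Conditions: Ph3PCH3Br, KOtBu, toluene, 80 °C
Reagents that add atoms: methyltriphenylphosphonium bromide, C[P+](c1ccccc1)(c1ccccc1)c1ccccc1.[Br-]
Why: Wittig methylenation of the hindered 8-ketone, as is routine for 8-oxo-17-norlabdanes; C9 already has its thermodynamic configuration, so the basic ylide cannot degrade it.

Step 15
Reactants: 28 (13R)-13,20-bis(tert-butyldimethylsilyloxy)-2α,3α-isopropylidenedioxylabda-8(17),14-diene
Product: 29 (13R)-2α,3α-isopropylidenedioxylabda-8(17),14-diene-13,20-diol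
Conditions: Bu4NF, THF, 65 °C
Reagents that add atoms: none
Why: Fluoride cleavage of both silyl ethers, driven by Si–F bond formation; the acetonide and the alkenes are inert.

Step 16
Reactants: 29 (13R)-2α,3α-isopropylidenedioxylabda-8(17),14-diene-13,20-diol
Product: 30 (13R)-20-acetoxy-2α,3α-isopropylidenedioxylabda-8(17),14-dien-13-ol
Conditions: Ac2O, pyridine, CH2Cl2, 0 → 25 °C
Reagents that add atoms: acetic anhydride, CC(=O)OC(C)=O
Why: Acetylation of the primary C20–OH; the tertiary allylic C13–OH does not react with Ac2O/pyridine in the absence of a nucleophilic catalyst.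

Step 17
Reactants: 30 (13R)-20-acetoxy-2α,3α-isopropylidenedioxylabda-8(17),14-dien-13-ol
Product: 31 (13R)-20-acetoxylabda-8(17),14-diene-2α,3α,13-triol
Conditions: AcOH/H2O/THF (3:1:1), 40 °C
Reagents that add atoms: none
Why: Mild acid hydrolysis of the acetonide; the acetate, the exocyclic alkene and the tertiary allylic alcohol tolerate aqueous acetic acid at this temperature.

Step 18
Reactants: 31 (13R)-20-acetoxylabda-8(17),14-diene-2α,3α,13-triol; 32 angelic acid [(Z)-2-methylbut-2-enoic acid]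
Product: 34 (13R)-20-acetoxy-2α-angeloyloxylabda-8(17),14-diene-3α,13-diol, via mixed anhydride 33 (not isolated)
Conditions: 32, 2,4,6-Cl3C6H2COCl, Et3N, toluene, 25 °C; then 31, 75 °C
Reagents that add atoms: none
Why: Yamaguchi-type esterification through the mixed anhydride without a nucleophilic catalyst keeps the Z (angelate) geometry; the equatorial 2α-OH reacts, while the axial 3α-OH next to the gem-dimethyl carbon and the tertiary 13-OH do not.

Step 19
Reactants: 34 (13R)-20-acetoxy-2α-angeloyloxylabda-8(17),14-diene-3α,13-diol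
Product: 35 (13R)-20-acetoxy-2α-angeloyloxylabda-8(17),14-diene-3α,7α,13-triol (CNP0251485.1)
Conditions: SeO2 (0.5 equiv), tBuOOH, CH2Cl2, 0 → 25 °C
Reagents that add atoms: selenium dioxide, O=[Se]=O; tert-butyl hydroperoxide, CC(C)(C)OO
Why: Riley allylic oxidation (ene reaction of SeO2, then a 2,3-shift) attacks the ring CH2 (C7) of the exocyclic alkene and delivers the axial 7α-alcohol, as is known for labd-8(17)-enes; the electron-poor angelate and the vinyl group, which has no allylic hydrogen, are not oxidised.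

## Compound list

1 | cyclopent-2-en-1-one | O=C1C=CCC1 | starting material
2 | formaldehyde | C=O | starting material
3 | 2-(hydroxymethyl)cyclopent-2-en-1-one | O=C1CCC=C1CO | intermediate
4 | 2-{[(tert-butyldimethylsilyl)oxy]methyl}cyclopent-2-en-1-one | O=C1CCC=C1CO[Si](C)(C)C(C)(C)C | intermediate
5 | 1-chloro-3-methylbut-2-ene (prenyl chloride) | CC(C)=CCCl | starting material
6 | prenylmagnesium chloride | CC(C)=CC[Mg]Cl | intermediate
7 | trimethyl(3-methylbut-2-en-1-yl)silane | CC(C)=CC[Si](C)(C)C | intermediate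
8 | allyl methyl carbonate | C=CCOC(=O)OC | starting material
9 | tert-butyldimethyl{[(5S)-5-(2-methylbut-3-en-2-yl)-2-[(trimethylsilyl)oxy]cyclopent-1-en-1-yl]methoxy}silane | C[Si](C)(C)OC1=C(CO[Si](C)(C)C(C)(C)C)[C@H](C(C)(C)C=C)CC1 | intermediate
10 | (2S,3S)-2-allyl-2-{[(tert-butyldimethylsilyl)oxy]methyl}-3-(2-methylbut-3-en-2-yl)cyclopentan-1-one (allyl trans to the tert-alkyl group) | O=C1CC[C@@H](C(C)(C)C=C)[C@@]1(CC=C)CO[Si](C)(C)C(C)(C)C | intermediate
11 | (3aS,7aS)-7a-{[(tert-butyldimethylsilyl)oxy]methyl}-4,4-dimethyl-2,3,3a,4,7,7a-hexahydro-1H-inden-1-one (trans-fused) | O=C1CC[C@H]2C(C)(C)C=CC[C@]12CO[Si](C)(C)C(C)(C)C | intermediate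
12 | (3aS,5S,6R,7aS)-7a-{[(tert-butyldimethylsilyl)oxy]methyl}-5,6-dihydroxy-4,4-dimethyloctahydro-1H-inden-1-one (both OH on the face opposite to CH2OSi) | O=C1CC[C@H]2C(C)(C)[C@H](O)[C@H](O)C[C@]12CO[Si](C)(C)C(C)(C)C | intermediate
13 | 5,6-O-isopropylidene acetal (acetonide) of 12 | O=C1CC[C@H]2C(C)(C)[C@H](O3)[C@H](OC3(C)C)C[C@]12CO[Si](C)(C)C(C)(C)C | intermediate
14 | (S)-(2-methyloxiran-2-yl)methanol [(S)-2-methylglycidol] | C[C@]1(CO)CO1 | starting material
15 | lithium acetylide–ethylenediamine complex | [Li]C#C.NCCN | starting material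
16 | (R)-2-methylpent-4-yne-1,2-diol | OC[C@](C)(O)CC#C | intermediate
17 | (R)-2-hydroxy-2-methylpent-4-ynal | O=C[C@](C)(O)CC#C | intermediate
18 | (R)-3-methylhex-1-en-5-yn-3-ol | C=C[C@](C)(O)CC#C | intermediate
19 | (R)-tert-butyldimethyl[(3-methylhex-1-en-5-yn-3-yl)oxy]silane | C=C[C@](C)(O[Si](C)(C)C(C)(C)C)CC#C | intermediate
20 | dicyclohexyl[(1E,4R)-4-{[tert-butyl(dimethyl)silyl]oxy}-4-methylhexa-1,5-dien-1-yl]borane | C=C[C@](C)(O[Si](C)(C)C(C)(C)C)C/C=C/B(C1CCCCC1)C1CCCCC1 | intermediate
21 | (R)-4-[(tert-butyldimethylsilyl)oxy]-4-methylhex-5-enal | C=C[C@](C)(O[Si](C)(C)C(C)(C)C)CCC=O | intermediate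
22 | (R)-tert-butyl[(6,6-dibromo-3-methylhex-1-en-3-yl)oxy]dimethylsilane | C=C[C@](C)(O[Si](C)(C)C(C)(C)C)CCC(Br)Br | intermediate
23 | 1-lithio derivative of 22 (1,1-dibromoalkyllithium) | C=C[C@](C)(O[Si](C)(C)C(C)(C)C)CCC([Li])(Br)Br | intermediate
24 | lithium alkoxide of the C8 adduct of 23 with 13 (C8 configuration not defined) | C=C[C@](C)(O[Si](C)(C)C(C)(C)C)CCC(Br)(Br)C1(O[Li])CC[C@H]2C(C)(C)[C@H](O3)[C@H](OC3(C)C)C[C@]12CO[Si](C)(C)C(C)(C)C | intermediate
25 | β-oxido carbenoid from 24 (C8 and C9 configuration not defined) | C=C[C@](C)(O[Si](C)(C)C(C)(C)C)CCC([Li])(Br)C1(O[Li])CC[C@H]2C(C)(C)[C@H](O3)[C@H](OC3(C)C)C[C@]12CO[Si](C)(C)C(C)(C)C | intermediate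
26 | ring-expanded lithium enolate (C8–O–Li, C8=C9) | C=C[C@](C)(O[Si](C)(C)C(C)(C)C)CCC1=C(O[Li])CC[C@H]2C(C)(C)[C@H](O3)[C@H](OC3(C)C)C[C@]12CO[Si](C)(C)C(C)(C)C | intermediate
27 | (13R)-13,20-bis(tert-butyldimethylsilyloxy)-2α,3α-isopropylidenedioxy-17-norlabd-14-en-8-one (5α-H, 9α-H, 10β-CH2O) | C=C[C@](C)(O[Si](C)(C)C(C)(C)C)CC[C@H]1C(=O)CC[C@H]2C(C)(C)[C@H](O3)[C@H](OC3(C)C)C[C@]12CO[Si](C)(C)C(C)(C)C | intermediate
28 | (13R)-13,20-bis(tert-butyldimethylsilyloxy)-2α,3α-isopropylidenedioxylabda-8(17),14-diene | C=C[C@](C)(O[Si](C)(C)C(C)(C)C)CC[C@H]1C(=C)CC[C@H]2C(C)(C)[C@H](O3)[C@H](OC3(C)C)C[C@]12CO[Si](C)(C)C(C)(C)C | intermediate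
29 | (13R)-2α,3α-isopropylidenedioxylabda-8(17),14-diene-13,20-diol | C=C[C@](C)(O)CC[C@H]1C(=C)CC[C@H]2C(C)(C)[C@H](O3)[C@H](OC3(C)C)C[C@]12CO | intermediate
30 | (13R)-20-acetoxy-2α,3α-isopropylidenedioxylabda-8(17),14-dien-13-ol | C=C[C@](C)(O)CC[C@H]1C(=C)CC[C@H]2C(C)(C)[C@H](O3)[C@H](OC3(C)C)C[C@]12COC(C)=O | intermediate
31 | (13R)-20-acetoxylabda-8(17),14-diene-2α,3α,13-triol | C=C[C@](C)(O)CC[C@H]1C(=C)CC[C@H]2C(C)(C)[C@H](O)[C@H](O)C[C@]12COC(C)=O | intermediate
32 | angelic acid [(Z)-2-methylbut-2-enoic acid] | C/C=C(/C)C(=O)O | starting material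
33 | angelic 2,4,6-trichlorobenzoic anhydride | C/C=C(/C)C(=O)OC(=O)c1c(Cl)cc(Cl)cc1Cl | intermediate
34 | (13R)-20-acetoxy-2α-angeloyloxylabda-8(17),14-diene-3α,13-diol | C=C[C@](C)(O)CC[C@H]1C(=C)CC[C@H]2C(C)(C)[C@H](O)[C@H](OC(=O)/C(C)=C\C)C[C@]12COC(C)=O | intermediate
35 | (13R)-20-acetoxy-2α-angeloyloxylabda-8(17),14-diene-3α,7α,13-triol (CNP0251485.1) | C=C[C@](C)(O)CC[C@H]1C(=C)[C@H](O)C[C@H]2C(C)(C)[C@H](O)[C@H](OC(=O)/C(C)=C\C)C[C@]12COC(C)=O | target

## Step count and risks

Total step count: 19. Longest linear sequence: 13 steps (steps 1, 2, 4–7, 13–19); the side-chain branch is 5 steps (8–12) and the silane branch 1 step (3).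

Steps most likely to fail:

Step 4 (the proposed new enantioselective conjugate reverse-prenylation). Risks are low enantioselectivity, 1,2-addition, or ionisation of the allylic silyl ether. The fallback uses known chemistry and replaces asymmetric catalysis by a classical resolution; it sets out from 4 (with 7 and 8) and comes back at 12. Achiral Tf2NH (1 mol %, the known silyl triflimide-catalysed conjugate Sakurai addition) gives the racemic enol ether, that is 9 together with its mirror image ent-9 F1. The same palladium allylation, metathesis and dihydroxylation as in steps 4–6 then give the racemates that contain ent-10 F2, ent-11 F3 and ent-12 F4 beside 10, 11 and 12. Acylation of the racemic diol with (1S)-camphanoyl chloride (pyridine, 0 °C) at the equatorial O-2 gives the camphanate of 12 F5 and the diastereomeric camphanate of ent-12 F6. These are separated by chromatography or crystallisation, and K2CO3/MeOH on F5 returns enantiopure 12.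

Step 13 (ring expansion). Risks are a sluggish addition of the hindered dibromoalkyllithium to the neopentyl ketone, enolisation, or migration of C7 in place of C10. The fallback is a stepwise epoxy-alcohol semipinacol route with a small, linear nucleophile; it sets out from 13 and 19 and comes back at 27. The lithium acetylide of 19 (n-BuLi, THF, −78 °C) adds to 13 to give the propargylic alcohol F7. NaAlH2(OCH2CH2OCH3)2 reduces it to the (E)-allylic alcohol F8. VO(acac)2/tBuOOH gives the hydroxyl-directed epoxy alcohol F9. ZnBr2 (CH2Cl2, 0 °C) triggers the semipinacol shift of C10 to C9 with ring enlargement to the 11-hydroxy-8-ketone F10. MsCl/Et3N then DBU gives the 9(11)-en-8-one F11. Conjugate reduction with [(Ph3P)CuH]6, followed by K2CO3/MeOH equilibration, gives 27.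

Step 19 (last-step allylic oxidation). Risks are attack on or isomerisation of the angelate, over-oxidation to the enone, or low conversion. The fallback moves the C–H oxidation ahead of the acetonide cleavage and the esterification, and places the angelate by a tin-directed acylation; it sets out from 30 and comes back at 35. SeO2/tBuOOH on 30 gives the 7α-hydroxy acetonide F12. AcOH/H2O/THF gives the tetraol F13. Bu2SnO (MeOH, reflux) forms the 2,3-O-dibutylstannylene acetal F14, which reacts with mixed anhydride 33 at 25 °C at the equatorial O-2 only, leaving the 3α-, 7α- and 13-hydroxyls free, to give 35.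

Further compounds
F1 | step 4 | ent-9, (5R)-enantiomer of silyl enol ether 9 | C[Si](C)(C)OC1=C(CO[Si](C)(C)C(C)(C)C)[C@@H](C(C)(C)C=C)CC1
F2 | step 4 | ent-10, (2R,3R)-enantiomer of 10 | O=C1CC[C@H](C(C)(C)C=C)[C@]1(CC=C)CO[Si](C)(C)C(C)(C)C
F3 | step 4 | ent-11, (3aR,7aR)-enantiomer of 11 | O=C1CC[C@@H]2C(C)(C)C=CC[C@@]12CO[Si](C)(C)C(C)(C)C
F4 | step 4 | ent-12, (3aR,5R,6S,7aR)-enantiomer of 12 | O=C1CC[C@@H]2C(C)(C)[C@@H](O)[C@@H](O)C[C@@]12CO[Si](C)(C)C(C)(C)C
F5 | step 4 | 6-O-[(1S)-camphanoyl] ester of 12 (O-2 in labdane numbering) | O=C1CC[C@H]2C(C)(C)[C@H](O)[C@H](OC(=O)[C@@]34CC[C@@](C)(C(=O)O3)C4(C)C)C[C@]12CO[Si](C)(C)C(C)(C)C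
F6 | step 4 | 6-O-[(1S)-camphanoyl] ester of ent-12 | O=C1CC[C@@H]2C(C)(C)[C@@H](O)[C@@H](OC(=O)[C@@]34CC[C@@](C)(C(=O)O3)C4(C)C)C[C@@]12CO[Si](C)(C)C(C)(C)C
F7 | step 13 | tertiary propargylic alcohol from 13 and the acetylide of 19 (C8 configuration not defined) | C=C[C@](C)(O[Si](C)(C)C(C)(C)C)CC#CC1(O)CC[C@H]2C(C)(C)[C@H](O3)[C@H](OC3(C)C)C[C@]12CO[Si](C)(C)C(C)(C)C
F8 | step 13 | (E)-allylic alcohol from F7 | C=C[C@](C)(O[Si](C)(C)C(C)(C)C)C/C=C/C1(O)CC[C@H]2C(C)(C)[C@H](O3)[C@H](OC3(C)C)C[C@]12CO[Si](C)(C)C(C)(C)C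
F9 | step 13 | 9,11-epoxy alcohol from F8 (epoxide configuration not defined) | C=C[C@](C)(O[Si](C)(C)C(C)(C)C)CC4OC4C1(O)CC[C@H]2C(C)(C)[C@H](O3)[C@H](OC3(C)C)C[C@]12CO[Si](C)(C)C(C)(C)C
F10 | step 13 | 11-hydroxy derivative of 27 (C9 and C11 configuration not defined) | C=C[C@](C)(O[Si](C)(C)C(C)(C)C)CC(O)C1C(=O)CC[C@H]2C(C)(C)[C@H](O3)[C@H](OC3(C)C)C[C@]12CO[Si](C)(C)C(C)(C)C
F11 | step 13 | 9(11)-dehydro derivative of 27 (exocyclic enone; alkene geometry not defined) | C=C[C@](C)(O[Si](C)(C)C(C)(C)C)CC=C1C(=O)CC[C@H]2C(C)(C)[C@H](O3)[C@H](OC3(C)C)C[C@]12CO[Si](C)(C)C(C)(C)C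
F12 | step 19 | (13R)-20-acetoxy-2α,3α-isopropylidenedioxylabda-8(17),14-diene-7α,13-diol | C=C[C@](C)(O)CC[C@H]1C(=C)[C@H](O)C[C@H]2C(C)(C)[C@H](O3)[C@H](OC3(C)C)C[C@]12COC(C)=O
F13 | step 19 | (13R)-20-acetoxylabda-8(17),14-diene-2α,3α,7α,13-tetraol | C=C[C@](C)(O)CC[C@H]1C(=C)[C@H](O)C[C@H]2C(C)(C)[C@H](O)[C@H](O)C[C@]12COC(C)=O
F14 | step 19 | 2,3-O-dibutylstannylene acetal of F13 | C=C[C@](C)(O)CC[C@H]1C(=C)[C@H](O)C[C@H]2C(C)(C)[C@H](O3)[C@H](O[Sn]3(CCCC)CCCC)C[C@]12COC(C)=O
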